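**Retrosynthetic overview**

- The target is 2-methoxy-6,7-dimethyl-8-(2,4,5-trimethoxyphenyl)naphthalene-1,4-dione. The strategy rests on ring C: oxygen on C2' and C5' (para to each other), a further OMe on C4', H on C3' and C6', and C1' bonded to C8 of the naphthoquinone. This is the 4-methoxyphenol pattern formed from a methoxy(1-methoxyvinyl)carbene of chromium (C3', C4', C5'), one CO (C2') and a terminal alkyne (C6', C1').
- Ring C is therefore disconnected to an 8-ethynylnaphthalene, with the quinone masked as a bis(methoxymethyl) ether, and (CO)5Cr=C(OMe)C(OMe)=CH2. The C8–C1' biaryl bond is the former aryl–alkyne bond, so no aryl–aryl coupling is needed.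
- Ring B is disconnected by a Diels–Alder reaction between 2-methoxy-1,4-benzoquinone (ring A, purchased) and an (E)-1-(silylethynyl)-2,3-dimethylbuta-1,3-diene. The diene comes from 2-methylbut-1-en-3-yne by methylalumination/iodination and Sonogashira coupling.
- Ring order: A purchased; B by cycloaddition and aromatisation (steps 3 and 4); C last by benzannulation (step 9). The end game is O-methylation, acidic MOM removal and Ag2O oxidation.

Key step: step 9

Assumption: the target has no stereocentre and its C8–C1' axis carries no descriptor, so it is prepared as the racemate with respect to any hindered rotation about that bond.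

**Route**

Step 1
Reactants: 1 2-methylbut-1-en-3-yne
Product: 3 (1E)-1-iodo-2,3-dimethylbuta-1,3-diene, via dienyldimethylalane 2 (not isolated)
Conditions: Me3Al (2 equiv), Cp2ZrCl2 (20 mol %), CH2Cl2, 0 °C to rt; then I2, THF, −30 to 0 °C
Reagents that add atoms: trimethylaluminium C[Al](C)C; iodine II
Why: Negishi zirconium-catalysed methylalumination adds CH3 and Al syn across the terminal alkyne with Al on the terminal carbon and leaves the 1,1-disubstituted alkene alone, and iodinolysis of the C–Al bond with retention should give the E iodide, with iodine trans to the isopropenyl group as the later cycloaddition requires.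

Step 2
Reactants: 3 (1E)-1-iodo-2,3-dimethylbuta-1,3-diene; 4 ethynyltri(propan-2-yl)silane
Product: 5 [(3E)-4,5-dimethylhexa-3,5-dien-1-yn-1-yl]tri(propan-2-yl)silane
Conditions: Pd(PPh3)2Cl2 (2 mol %), CuI (4 mol %), Et3N, THF, rt
Reagents that add atoms: none
Why: Sonogashira coupling of an alkenyl iodide runs at room temperature with retention of alkene geometry, and the triisopropylsilyl cap keeps the alkyne inert through the next four steps.

Step 3
Reactants: 5 [(3E)-4,5-dimethylhexa-3,5-dien-1-yn-1-yl]tri(propan-2-yl)silane; 6 2-methoxycyclohexa-2,5-diene-1,4-dione (2-methoxy-1,4-benzoquinone)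
Product: 7 racemic cis-fused 2-methoxy-6,7-dimethyl-8-{[tri(propan-2-yl)silyl]ethynyl}-4a,5,8,8a-tetrahydronaphthalene-1,4-dione, with H-4a, H-8a and H-8 on the same face
Conditions: 5 (1.3 equiv), PhMe, 80 °C, dark
Reagents that add atoms: none
Why: Thermal Diels–Alder reaction at the unsubstituted C5=C6 bond of the quinone, in which C1=O (not a vinylogous ester carbonyl) is the stronger acceptor, so the unsubstituted diene terminus should bond to quinone C5 and the alkynyl-bearing terminus next to C1=O ("ortho" orientation); the three stereocentres follow from suprafacial endo addition of the E diene and are erased in step 4.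

Step 4
Reactants: 7 the tetrahydronaphthalenedione adduct
Product: 10 2-methoxy-6,7-dimethyl-8-{[tri(propan-2-yl)silyl]ethynyl}naphthalene-1,4-dione, via dihydronaphthalenediol 8 (not isolated), via dihydronaphthoquinone 9 (not isolated)
Conditions: Et3N (10 mol %), CH2Cl2, rt; then DDQ (2.2 equiv), rt
Reagents that add atoms: none
Why: Amine-catalysed enolisation of the ene-dione gives the aromatic hydroquinone, which DDQ should oxidise to the quinone and then dehydrogenate at the doubly activated C5 and C8 positions (quinone DDQ aromatisation), with the silyl alkyne and methyl groups untouched.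

Step 5
Reactants: 10 the 8-(silylethynyl)naphthoquinone
Product: 11 2-methoxy-6,7-dimethyl-8-{[tri(propan-2-yl)silyl]ethynyl}naphthalene-1,4-diol
Conditions: Na2S2O4, EtOAc/H2O, rt, Ar
Reagents that add atoms: none
Why: Two-phase dithionite reduction of a 1,4-naphthoquinone to its hydroquinone is fast and leaves the silyl alkyne alone; the air-sensitive diol is carried on at once.

Step 6
Reactants: 11 the naphthalene-1,4-diol
Product: 12 {[7-methoxy-5,8-bis(methoxymethoxy)-2,3-dimethylnaphthalen-1-yl]ethynyl}tri(propan-2-yl)silane
Conditions: NaH (2.5 equiv), MOMCl (3 equiv), DMF, 0 °C to rt, Ar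
Reagents that add atoms: chloromethyl methyl ether COCCl
Why: Williamson O-alkylation of both aryloxides with the reactive chloromethyl ether should outrun any addition of the peri aryloxide to the silyl-capped alkyne, and the resulting acetals withstand fluoride, the neutral benzannulation and carbonate/MeI yet come off later with acid alone.

Step 7
Reactants: 12 the bis(methoxymethyl) ether
Product: 13 8-ethynyl-2-methoxy-1,4-bis(methoxymethoxy)-6,7-dimethylnaphthalene
Conditions: TBAF (1.2 equiv), THF, 0 °C to rt
Reagents that add atoms: none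
Why: Fluoride-induced protodesilylation of an alkynylsilane; aryl MOM and methyl ethers are stable to TBAF.

Step 8
Reactants: 14 methyl vinyl ether; 15 Cr(CO)6
Product: 18 pentacarbonyl[methoxy(1-methoxyethenyl)carbene]chromium, via 1-methoxyvinyllithium 16 (not isolated), via lithium acylchromate 17 (not isolated)
Conditions: t-BuLi, THF, −78 to 0 °C; Cr(CO)6, 0 °C to rt; solvent switch, Me3OBF4, CH2Cl2, 0 °C
Reagents that add atoms: trimethyloxonium tetrafluoroborate C[O+](C)C.F[B-](F)(F)F
Why: Fischer carbene synthesis, in which alpha-lithiation of the enol ether, addition of the vinyllithium to a CO ligand of Cr(CO)6 and O-methylation of the acyl chromate should give the complex, as for the related isopropenyl and dihydropyranyl complexes; it is filtered quickly through deactivated silica and used fresh.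

Step 9
Reactants: 13 8-ethynyl-2-methoxy-1,4-bis(methoxymethoxy)-6,7-dimethylnaphthalene; 18 pentacarbonyl[methoxy(1-methoxyethenyl)carbene]chromium
Product: 20 4,5-dimethoxy-2-[7-methoxy-5,8-bis(methoxymethoxy)-2,3-dimethylnaphthalen-1-yl]phenol, via tricarbonylchromium arene complex 19 (not isolated)
Conditions: 18 (1.5 equiv), THF (0.05 M in 13), 50 °C, Ar; then air, daylight, Et2O, rt
Reagents that add atoms: none
Why: Heating makes 18 lose one cis CO, the alkyne binds and inserts with its CH carbon on the carbene carbon (C5'–C6'), CO inserts at the new naphthyl-bearing carbene carbon to give an η4-vinylketene (C1'–C2'), and the dienylketene closes between the ketene carbon and the vinyl CH2 (C2'–C3') before enolising to the phenol as its Cr(CO)3 complex 19, which air and light demetalate. The closest known reactions are Dötz benzannulations of isopropenyl and of cyclic alpha-alkoxyvinyl (dihydropyranyl) methoxycarbene complexes of zerovalent chromium with terminal aryl alkynes, ortho-substituted ones included. Ring C is the only ring closed, by a thermal 6π electrocyclisation within the chromium coordination sphere. No stereocentre is created and the C8–C1' axis arises as a racemate. The regiochemistry needed, naphthyl on C1' beside the CO-derived C2', follows from steric control in the insertion of a terminal alkyne, which places the large substituent away from the carbene carbon, and an alkenyl chromium carbene inserts CO readily, so phenol formation should prevail over cyclisation without CO. Excess 18 and dilution should suppress double alkyne insertion, and the MOM ethers, the aryl methyl ether and the ring B methyl groups are inert under these neutral conditions.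

Step 10
Reactants: 20 the ring C phenol
Product: 21 2-methoxy-1,4-bis(methoxymethoxy)-6,7-dimethyl-8-(2,4,5-trimethoxyphenyl)naphthalene
Conditions: MeI, K2CO3, DMF, rt, Ar
Reagents that add atoms: iodomethane CI
Why: Williamson methylation of the phenoxide, done promptly because the electron-rich 4-methoxyphenol is oxidation-prone; MOM ethers are stable to carbonate.

Step 11
Reactants: 21 the trimethoxyphenyl bis(methoxymethyl) ether
Product: 22 2-methoxy-6,7-dimethyl-8-(2,4,5-trimethoxyphenyl)naphthalene-1,4-diol
Conditions: 3 M HCl (aq.), MeOH/THF, 45 °C, Ar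
Reagents that add atoms: none
Why: Acid-catalysed acetal exchange with methanol should remove both MOM groups as dimethoxymethane, while the four aryl methyl ethers are inert to dilute HCl.

Step 12
Reactants: 22 the naphthalene-1,4-diol
Product: 23 2-methoxy-6,7-dimethyl-8-(2,4,5-trimethoxyphenyl)naphthalene-1,4-dione (target, CNP0272937.0)
Conditions: Ag2O, Na2SO4, Et2O, rt
Reagents that add atoms: none
Why: Ag2O dehydrogenation of a hydroquinone to the quinone is neutral and should leave the 1,2,4-trimethoxyphenyl ring alone, which a one-electron oxidant such as (NH4)2Ce(NO3)6 would attack.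

**Compound list**

1 | 2-methylbut-1-en-3-yne | C=C(C)C#C | starting material
2 | [(1E)-2,3-dimethylbuta-1,3-dien-1-yl]dimethylalane | C=C(C)/C(C)=C/[Al](C)C | intermediate
3 | (1E)-1-iodo-2,3-dimethylbuta-1,3-diene | C=C(C)/C(C)=C/I | intermediate
4 | ethynyltri(propan-2-yl)silane | C#C[Si](C(C)C)(C(C)C)C(C)C | starting material
5 | [(3E)-4,5-dimethylhexa-3,5-dien-1-yn-1-yl]tri(propan-2-yl)silane | C=C(C)/C(C)=C/C#C[Si](C(C)C)(C(C)C)C(C)C | intermediate
6 | 2-methoxycyclohexa-2,5-diene-1,4-dione | COC1=CC(=O)C=CC1=O | starting material
7 | racemic cis-fused 2-methoxy-6,7-dimethyl-8-{[tri(propan-2-yl)silyl]ethynyl}-4a,5,8,8a-tetrahydronaphthalene-1,4-dione, H-4a, H-8 and H-8a all cis (one enantiomer drawn) | COC1=CC(=O)[C@@H]2CC(C)=C(C)[C@H](C#C[Si](C(C)C)(C(C)C)C(C)C)[C@@H]2C1=O | intermediate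
8 | racemic 2-methoxy-6,7-dimethyl-8-{[tri(propan-2-yl)silyl]ethynyl}-5,8-dihydronaphthalene-1,4-diol | COc1cc(O)c2c(c1O)C(C#C[Si](C(C)C)(C(C)C)C(C)C)C(C)=C(C)C2 | intermediate
9 | racemic 2-methoxy-6,7-dimethyl-8-{[tri(propan-2-yl)silyl]ethynyl}-5,8-dihydronaphthalene-1,4-dione | COC1=CC(=O)C2=C(C1=O)C(C#C[Si](C(C)C)(C(C)C)C(C)C)C(C)=C(C)C2 | intermediate
10 | 2-methoxy-6,7-dimethyl-8-{[tri(propan-2-yl)silyl]ethynyl}naphthalene-1,4-dione | COC1=CC(=O)c2cc(C)c(C)c(C#C[Si](C(C)C)(C(C)C)C(C)C)c2C1=O | intermediate
11 | 2-methoxy-6,7-dimethyl-8-{[tri(propan-2-yl)silyl]ethynyl}naphthalene-1,4-diol | COc1cc(O)c2cc(C)c(C)c(C#C[Si](C(C)C)(C(C)C)C(C)C)c2c1O | intermediate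
12 | {[7-methoxy-5,8-bis(methoxymethoxy)-2,3-dimethylnaphthalen-1-yl]ethynyl}tri(propan-2-yl)silane | COCOc1cc(OC)c(OCOC)c2c(C#C[Si](C(C)C)(C(C)C)C(C)C)c(C)c(C)cc12 | intermediate
13 | 8-ethynyl-2-methoxy-1,4-bis(methoxymethoxy)-6,7-dimethylnaphthalene | C#Cc1c(C)c(C)cc2c(OCOC)cc(OC)c(OCOC)c12 | intermediate
14 | methyl vinyl ether (methoxyethene) | C=COC | starting material
15 | Cr(CO)6, hexacarbonylchromium | O=C=[Cr](=C=O)(=C=O)(=C=O)(=C=O)=C=O | starting material
16 | 1-methoxyvinyllithium | [Li]C(=C)OC | intermediate
17 | lithium pentacarbonyl(2-methoxyprop-2-enoyl)chromate | [Li+].COC(=C)C([O-])=[Cr](=C=O)(=C=O)(=C=O)(=C=O)=C=O | intermediate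
18 | pentacarbonyl[methoxy(1-methoxyethenyl)carbene]chromium | COC(=C)C(OC)=[Cr](=C=O)(=C=O)(=C=O)(=C=O)=C=O | intermediate
19 | tricarbonylchromium complex of 20, Cr(CO)3 bound η6 to ring C (hapticity not encoded; the SMILES lists the two components) | COCOc1cc(OC)c(OCOC)c2c(-c3cc(OC)c(OC)cc3O)c(C)c(C)cc12.O=C=[Cr](=C=O)=C=O | intermediate
20 | 4,5-dimethoxy-2-[7-methoxy-5,8-bis(methoxymethoxy)-2,3-dimethylnaphthalen-1-yl]phenol | COCOc1cc(OC)c(OCOC)c2c(-c3cc(OC)c(OC)cc3O)c(C)c(C)cc12 | intermediate
21 | 2-methoxy-1,4-bis(methoxymethoxy)-6,7-dimethyl-8-(2,4,5-trimethoxyphenyl)naphthalene | COCOc1cc(OC)c(OCOC)c2c(-c3cc(OC)c(OC)cc3OC)c(C)c(C)cc12 | intermediate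
22 | 2-methoxy-6,7-dimethyl-8-(2,4,5-trimethoxyphenyl)naphthalene-1,4-diol | COc1cc(O)c2cc(C)c(C)c(-c3cc(OC)c(OC)cc3OC)c2c1O | intermediate
23 | 2-methoxy-6,7-dimethyl-8-(2,4,5-trimethoxyphenyl)naphthalene-1,4-dione | COC1=CC(=O)c2cc(C)c(C)c(-c3cc(OC)c(OC)cc3OC)c2C1=O | target

**Step count**

Total: 12 steps. Longest linear sequence: 11 steps (steps 1–7 and 9–12, from 2-methylbut-1-en-3-yne). Step 8 is a one-step side branch.

**Steps most likely to fail**

Step 9. Insertion of the alkyne, which is flanked by the C7 methyl and the peri C1 acetal, may be slow. The labile alpha-methoxyvinyl carbene complex could then decompose, take up two alkynes, or close without CO insertion.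

The fallback builds ring B with ring C already attached and sets out from iodide 3. Suzuki–Miyaura coupling of 3 with commercial 2,4,5-trimethoxyphenylboronic acid (Pd(PPh3)4, K2CO3, dioxane/H2O, 80 °C) should give 1-[(1E)-2,3-dimethylbuta-1,3-dien-1-yl]-2,4,5-trimethoxybenzene F1 with retention of geometry. Thermal Diels–Alder reaction of F1 with quinone 6 (PhMe, 100 °C), under the same orientation rule as step 3, should give the cis-fused adduct 2-methoxy-6,7-dimethyl-8-(2,4,5-trimethoxyphenyl)-4a,5,8,8a-tetrahydronaphthalene-1,4-dione F2. Enolisation with Et3N and dehydrogenation with activated MnO2 should then aromatise F2 directly to the target. This fallback comes back to the route at 23.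

Step 3. The diene may add in the reverse orientation, with the alkynyl terminus bonding beside C4=O, because the alkynyl group is only a weak director. This would lead into the 5-alkynyl series.

The fallback sets out from diene 5 and uses a bromine-directed dienophile. Dakin oxidation of 5-bromovanillin (H2O2, NaOH) gives 2-bromo-6-methoxybenzene-1,4-diol F3. Oxidation with FeCl3 gives 2-bromo-6-methoxycyclohexa-2,5-diene-1,4-dione F4. Cycloaddition of 5 occurs at the bromine-bearing double bond of F4, where the unsubstituted diene terminus goes to the CH carbon. It should give 8a-bromo-2-methoxy-6,7-dimethyl-8-{[tri(propan-2-yl)silyl]ethynyl}-4a,5,8,8a-tetrahydronaphthalene-1,4-dione F5. Et3N removes HBr from F5 to give the dihydronaphthoquinone. This fallback comes back to the route at 9, which the DDQ stage of step 4 converts to 10.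

Step 6. Air re-oxidation of the diol, or addition of the peri C1 aryloxide to the neighbouring alkyne, may compete with the double O-alkylation.

The fallback sets out from adduct 7 and protects before aromatising. Treatment of 7 with NaH (3 equiv) and MOMCl in THF/DMF at 0 °C should cause double enolisation and O-alkylation. This gives racemic {[7-methoxy-5,8-bis(methoxymethoxy)-2,3-dimethyl-1,4-dihydronaphthalen-1-yl]ethynyl}tri(propan-2-yl)silane F6 without a free hydroquinone ever being handled. DDQ (1.1 equiv, PhH, rt) then dehydrogenates the 5,8-dihydro ring. This fallback comes back to the route at 12 and skips steps 4 and 5.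

**Further compounds**

F1 | step 9 | 1-[(1E)-2,3-dimethylbuta-1,3-dien-1-yl]-2,4,5-trimethoxybenzene | C=C(C)/C(C)=C/c1cc(OC)c(OC)cc1OC
F2 | step 9 | racemic cis-fused 2-methoxy-6,7-dimethyl-8-(2,4,5-trimethoxyphenyl)-4a,5,8,8a-tetrahydronaphthalene-1,4-dione, H-4a, H-8 and H-8a all cis (one enantiomer drawn) | COC1=CC(=O)[C@@H]2CC(C)=C(C)[C@H](c3cc(OC)c(OC)cc3OC)[C@@H]2C1=O
F3 | step 3 | 2-bromo-6-methoxybenzene-1,4-diol | COc1cc(O)cc(Br)c1O
F4 | step 3 | 2-bromo-6-methoxycyclohexa-2,5-diene-1,4-dione | COC1=CC(=O)C=C(Br)C1=O
F5 | step 3 | racemic cis-fused 8a-bromo-2-methoxy-6,7-dimethyl-8-{[tri(propan-2-yl)silyl]ethynyl}-4a,5,8,8a-tetrahydronaphthalene-1,4-dione, endo adduct (one enantiomer drawn) | COC1=CC(=O)[C@@H]2CC(C)=C(C)[C@H](C#C[Si](C(C)C)(C(C)C)C(C)C)[C@]2(Br)C1=O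
F6 | step 6 | racemic {[7-methoxy-5,8-bis(methoxymethoxy)-2,3-dimethyl-1,4-dihydronaphthalen-1-yl]ethynyl}tri(propan-2-yl)silane | COCOc1cc(OC)c(OCOC)c2c1CC(C)=C(C)C2C#C[Si](C(C)C)(C(C)C)C(C)C
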